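The data are simulated with constants of no real substance; scatter was added.

When, up to 40 h, does this flask hold most left-handed product, and how much? Saturday's run is this same flask, followed so far.

the same everywhere: left-handed substrate 0.50 M; right-handed substrate 0.50 M

| charge | coupling partner | protic impurity | remark | time |
|---|---|---|---|---|
| Saturday's | 0.50 M (fed, over 40 min) | 0.050 M | the very flask that is asked about, followed so far |  |
| flask | 0.500 M (fed, over 40 min) | 0.0500 M |  | 40 h |

Saturday's run (percent of the left-handed substrate and right-handed substrate together charged)

| time / h | left-handed product / % | left-handed substrate / % |
|---|---|---|
| 0.250 | 4 | 43 |
| 0.500 | 14 | 35 |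
| 0.833 | 21 | 27 |
| 1.50 | 26 | 22 |
| 3.00 | 27 | 24 |

(standard deviation of a reading: 1.5 percentage points)

- coupling partner is single-handed; left-handed substrate and right-handed substrate are mirror images of each other, charged as a racemate, each of them at the stated concentration
- the handed part of coupling partner does not stay in what it makes, so the products of the two hands are mirror images too

You can bracket the answer, with the symmetric case as the zero of the scale. The two products are mirror images, so equal amounts of them are the neutral state, the value under thermodynamic control. If the protic impurity takes one coupling partner each, the rest couples, and the racemic floor F is 22.5% of both substrates together, the usable partner shared equally between the hands. Going wholly to the left hand, that partner gives 45.0% as a crude upper bound. The readings narrow this as an estimate, not as a bound: left-handed substrate reads 22% at 1.50 h, so about 28.0% had coupled on that hand by then, a figure that carries the scatter of one reading. My own reckoning puts the peak between 1.50 h and 3.00 h, where the product readings 26% and 27% differ by 1 percentage point against a scatter of 1.5 points.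

The forecast says 3 h and 27%, inside the bracket from 22.5% to 45.0%, “then flat or slowly falling”. The flask peaks at 1.63 h with 26.2%.

    left-handed product ⇌ right-handed product (k = 0.00258 min⁻¹)
    coupling partner + right-handed substrate → right-handed product (k = 0.0602 M⁻¹ min⁻¹)
    coupling partner + protic impurity → quenched reagent (k = 0.596 M⁻¹ min⁻¹)
    coupling partner + left-handed substrate → left-handed product (k = 0.123 M⁻¹ min⁻¹)

In this flask the half-life of coupling partner by the left-hand coupling, 0.19 h, is far shorter than the 4.5 h half-life of left-handed product turning into right-handed product, forward rate alone. At the peak, coupling partner is down to 1.53% of its charge, and by 40.0 h left-handed product has come down to 22.5%, level with right-handed product at 22.5% and with F at 22.5%. For the neighbour charged with 0.30 M of coupling partner, F reckons 12.5%, and that flask ends with 12.8% of left-handed product.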